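Working numbering: C1 (OAc), C2 and C3 (OH), C4=C5 (C5 bears C7H2OBz), C6 (OBz). C3 is an allylic carbinol on the hydrogen-bearing alkene carbon C4, so the cyclohexene ring is cut at C3–C4. One CrCl2/NiCl2 alkenyl iodide–aldehyde coupling forges this bond, closes the carbocycle and sets C3. The precursor is an open-chain C3 aldehyde with a C4 iodide cis to C6. It already carries both benzoates (C6, C7) and a C1/C2 acetonide, so only acetonide removal and C1 acetylation follow. L-Arabinose delivers C6, C1 and C2, and a hydroxyl-directed anti-carbomagnesiation fixes the iodoalkene geometry.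

Key step: step 9

Remark: atom labels C1–C7 follow the working numbering of the target in all intermediates; 10 is formulated as the cyclic siloxane, and any open-chain isopropoxysilane that persists would be oxidised to 11 in the same way.

Step 1
Reactants: 1 L-arabinose
Product: 2 3,4-O-isopropylidene-L-arabinopyranose (anomeric mixture; the acetonide oxygens are O1/O2 of the target)
Conditions: Me2C(OMe)2 (1.5 equiv), p-TsOH·H2O (cat.), DMF, rt; Et3N quench
Reagents that add atoms: 2,2-dimethoxypropane, COC(C)(C)OC
Why: Acid-catalysed transketalisation takes the cis O3/O4 pair of the pyranose, and the arabinose centres C2, C3 and C4 (target C6, C1 and C2) are carried over unchanged from the chiral pool.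

Step 2
Reactants: 2 3,4-O-isopropylidene-L-arabinopyranose; 3 dimethyl (1-diazo-2-oxopropyl)phosphonate (Ohira–Bestmann reagent)
Product: 5 1,2-dideoxy-4,5-O-isopropylidene-L-arabino-hex-1-ynitol (terminal alkyne C4≡C5; free C6 and C3 hydroxyls), via dimethyl (diazomethyl)phosphonate 4 (not isolated)
Conditions: 3 (1.6 equiv), K2CO3 (3 equiv), MeOH, rt to 40 °C
Reagents that add atoms: dimethyl (1-diazo-2-oxopropyl)phosphonate 3, COP(=O)(OC)C(=[N+]=[N-])C(C)=O
Why: Seyferth–Gilbert homologation in the Ohira–Bestmann version, in which methanolysis of 3 gives 4, 4 olefinates the open-chain aldehyde in equilibrium with lactol 2, and loss of N2 with a 1,2-hydride shift gives the alkyne under carbonate base mild enough to leave C6 untouched.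

Step 3
Reactants: 5 1,2-dideoxy-4,5-O-isopropylidene-L-arabino-hex-1-ynitol
Product: 6 6-O-(tert-butyldimethylsilyl)-1,2-dideoxy-4,5-O-isopropylidene-L-arabino-hex-1-ynitol (C3–OTBS; C6–OH free)
Conditions: TBSCl (1.05 equiv), imidazole, CH2Cl2, −10 to 0 °C
Reagents that add atoms: tert-butyldimethylsilyl chloride, CC(C)(C)[Si](C)(C)Cl
Why: Selective silylation, since the unhindered primary C3 hydroxyl reacts much faster than the secondary propargylic C6 hydroxyl, which has to stay free as the directing group of step 4.

Step 4
Reactants: 6 C3-silylated alkynol; 7 (chloromethyl)isopropoxydimethylsilane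
Product: 10 cyclic siloxane vinyl iodide (five-membered O6–SiMe2–C7H2–C5–C6 ring; exocyclic C5=C4HI, iodine cis to C6; C1/C2 acetonide; C3–OTBS), via Grignard reagent 8 (not isolated), via oxamagnesacycle 9 (not isolated)
Conditions: 7, Mg, THF, rt to 45 °C (gives 8, 3.5 equiv); 6, CuI (20 mol %), THF, −10 °C to rt; I2, THF, −40 to 0 °C; aq. NH4Cl/Na2S2O3
Reagents that add atoms: (chloromethyl)isopropoxydimethylsilane 7, CC(C)O[Si](C)(C)CCl; iodine, [I][I]
Why: Copper-catalysed anti-carbomagnesiation of a propargylic alcohol, in which the C6 magnesium alkoxide steers the silylmethyl group (the future C7) to the inner alkyne carbon C5 and keeps magnesium on C4 inside five-membered chelate 9, so iodinolysis with retention must place iodine cis to C6 (allenolate-type iodo-aldol or sterically ruled olefination routes would place it trans), after which the alkoxide closes onto silicon with loss of isopropoxide.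

Step 5
Reactants: 10 cyclic siloxane vinyl iodide
Product: 11 iodoalkenyl diol (C6–OH and C7H2–OH free; iodine cis to C6; C1/C2 acetonide; C3–OTBS)
Conditions: 30% H2O2, KF, KHCO3, THF/MeOH (1:1), rt
Reagents that add atoms: hydrogen peroxide, OO
Why: Tamao oxidation, in which peroxide adds to the activated alkoxysilane and C7 shifts from silicon to oxygen, so C7–Si becomes C7–OH without allylic transposition while vinyl iodide, acetonide and the primary TBS ether are inert to buffered peroxide.

Step 6
Reactants: 11 iodoalkenyl diol
Product: 12 C6,C7-dibenzoate (iodine cis to C6; C1/C2 acetonide; C3–OTBS)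
Conditions: BzCl (3 equiv), pyridine, DMAP (cat.), CH2Cl2, 0 °C to rt
Reagents that add atoms: benzoyl chloride, O=C(Cl)c1ccccc1
Why: DMAP-catalysed acylation places both final benzoates before the ring closure, so no protecting-group exchange and no temporary C3 protection are needed afterwards.

Step 7
Reactants: 12 C6,C7-dibenzoate
Product: 13 primary C3 alcohol (C6 and C7 benzoates; C1/C2 acetonide; iodine cis to C6)
Conditions: HF·pyridine, pyridine/THF, 0 °C to rt
Reagents that add atoms: none
Why: Fluoride-mediated desilylation in a weakly acidic buffer cleaves only the Si–O bond, conditions under which benzoates do not migrate and the acetonide and vinyl iodide persist.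

Step 8
Reactants: 13 primary C3 alcohol
Product: 14 vinyl iodide aldehyde (C3 aldehyde; C4 iodide cis to C6; C6 and C7 benzoates; C1/C2 acetonide)
Conditions: Dess–Martin periodinane (1.3 equiv), CH2Cl2, 0 °C to rt; used directly
Reagents that add atoms: none
Why: Dess–Martin oxidation stops at the aldehyde under non-basic conditions, so the epimerisable C2 centre of the cis-dioxolane aldehyde is kept.

Step 9
Reactants: 14 vinyl iodide aldehyde
Product: 17 cyclohexenol (C3–OH free and trans to O2; C1/C2 acetonide on one face; C3–OH and C6–OBz on the other face; C7H2OBz on C5), via alkenylchromium dichloride 15 (not isolated), via chromium alkoxide 16 (not isolated)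
Conditions: CrCl2 (8 equiv), NiCl2 (0.1 equiv), degassed DMSO, 0.005 M, rt; aqueous work-up
Reagents that add atoms: none
Why: Oxidative addition of the C4–I bond to zerovalent nickel (made in the flask from NiCl2 and CrCl2) keeps the alkene geometry, the alkenyl group passes to trivalent chromium to give 15, and this weakly basic, carbonyl-selective organometal adds to the C3 aldehyde to give 16, which is an intramolecular Nozaki–Hiyama–Kishi reaction, a known way to close cyclic allylic alcohols from iodoalkenyl aldehydes. The six-membered carbocycle closes in the 6-exo-trig mode, the carbonyl oxygen remaining outside the new ring. The cis-dioxolane holds the aldehyde and the C6 side chain on the same side of a five-membered ring, so the reacting ends are close and moderate dilution should suppress intermolecular coupling. C3 is set in a half-chair transition state in which the C6 benzoate is pseudoaxial (no A(1,2) strain with the C7 arm on C5), O2 is equatorial and therefore antiperiplanar to the forming C3–C4 bond, and the chromium-bound carbonyl oxygen occupies the pseudoequatorial site, which places the C3 hydroxyl trans to O2. The step needs attack on the aldehyde in the presence of two benzoates and integrity of C2 and of the alkene geometry; alkenylchromium reagents leave esters alone and do not enolise α-alkoxy aldehydes, and β,β-disubstituted alkenyl iodides couple with retention.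

Step 10
Reactants: 17 cyclohexenol
Product: 18 C1,C2,C3-triol (1S,2S,3R,6S in the working numbering; C6 and C7 benzoates)
Conditions: TFA/H2O (4:1), CH2Cl2, 0 °C
Reagents that add atoms: none
Why: Acid-catalysed acetal hydrolysis removes the only acetal, the esters survive cold aqueous acid, and the trans C6 benzoate/C1 hydroxyl pair cannot easily reach the cyclic intermediate needed for acyl migration.

Step 11
Reactants: 18 C1,C2,C3-triol
Product: 20 target CNP0213675.1 (C1 acetate; C2 and C3 hydroxyls; C6 and C7 benzoates; 1S,2S,3R,6S in the working numbering), via cyclic orthoacetate 19 (not isolated)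
Conditions: MeC(OMe)3 (1.3 equiv), CSA (cat.), MeCN, rt; then 80% aq. AcOH, 0 °C to rt
Reagents that add atoms: trimethyl orthoacetate, CC(OC)(OC)OC; water, O
Why: Orthoester formation and stereoelectronically controlled hydrolysis, in which the orthoacetate bridges the only cis-diol (O1/O2) as 19 and, in the favoured half-chair (C6 benzoate pseudoaxial, hence O1 axial and O2 equatorial), the hemiorthoester formed with water breaks its bond to the equatorial oxygen, which leaves the acetate on axial O1, whereas direct acylation would favour equatorial O2.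

Compound list
1 | L-arabinose (drawn open-chain) | O=C[C@H](O)[C@@H](O)[C@@H](O)CO | starting material
2 | 3,4-O-isopropylidene-L-arabinopyranose (anomeric mixture) | CC1(C)O[C@@H]2[C@@H](O)C(O)OC[C@@H]2O1 | intermediate
3 | dimethyl (1-diazo-2-oxopropyl)phosphonate | COP(=O)(OC)C(=[N+]=[N-])C(C)=O | starting material
4 | dimethyl (diazomethyl)phosphonate | COP(=O)(OC)C=[N+]=[N-] | intermediate
5 | 1,2-dideoxy-4,5-O-isopropylidene-L-arabino-hex-1-ynitol | CC1(C)O[C@H]([C@@H](O)C#C)[C@@H](O1)CO | intermediate
6 | 6-O-TBS-1,2-dideoxy-4,5-O-isopropylidene-L-arabino-hex-1-ynitol | CC1(C)O[C@H]([C@@H](O)C#C)[C@@H](O1)CO[Si](C)(C)C(C)(C)C | intermediate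
7 | (chloromethyl)isopropoxydimethylsilane | CC(C)O[Si](C)(C)CCl | starting material
8 | [(isopropoxydimethylsilyl)methyl]magnesium chloride | CC(C)O[Si](C)(C)C[Mg]Cl | intermediate
9 | oxamagnesacycle (Mg bridges O6 and C4; C5 bears the silylmethyl group) | CC1(C)O[C@H]([C@H]2O[Mg]C=C2C[Si](C)(C)OC(C)C)[C@@H](O1)CO[Si](C)(C)C(C)(C)C | intermediate
10 | cyclic siloxane vinyl iodide (iodine cis to C6) | CC1(C)O[C@H]([C@H]2O[Si](C)(C)C/C2=C/I)[C@@H](O1)CO[Si](C)(C)C(C)(C)C | intermediate
11 | iodoalkenyl C6,C7-diol (iodine cis to C6) | CC1(C)O[C@H]([C@@H](O)/C(CO)=C\I)[C@@H](O1)CO[Si](C)(C)C(C)(C)C | intermediate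
12 | C6,C7-dibenzoate, C3–OTBS | CC1(C)O[C@H]([C@@H](OC(=O)c2ccccc2)/C(COC(=O)c2ccccc2)=C\I)[C@@H](O1)CO[Si](C)(C)C(C)(C)C | intermediate
13 | C6,C7-dibenzoate, C3 primary alcohol | CC1(C)O[C@H]([C@@H](OC(=O)c2ccccc2)/C(COC(=O)c2ccccc2)=C\I)[C@@H](O1)CO | intermediate
14 | vinyl iodide aldehyde (precursor of the key step) | CC1(C)O[C@H]([C@@H](OC(=O)c2ccccc2)/C(COC(=O)c2ccccc2)=C\I)[C@@H](O1)C=O | intermediate
15 | alkenylchromium dichloride | CC1(C)O[C@H]([C@@H](OC(=O)c2ccccc2)/C(COC(=O)c2ccccc2)=C\[Cr](Cl)Cl)[C@@H](O1)C=O | intermediate
16 | chromium alkoxide of 17 | CC1(C)O[C@H]2[C@@H](O1)[C@H](O[Cr](Cl)Cl)C=C(COC(=O)c3ccccc3)[C@@H]2OC(=O)c3ccccc3 | intermediate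
17 | cyclohexenol with free C3 hydroxyl (product of the key step) | CC1(C)O[C@H]2[C@@H](O1)[C@H](O)C=C(COC(=O)c3ccccc3)[C@@H]2OC(=O)c3ccccc3 | intermediate
18 | C1,C2,C3-triol dibenzoate | O[C@H]1[C@@H](O)[C@H](O)C=C(COC(=O)c2ccccc2)[C@@H]1OC(=O)c1ccccc1 | intermediate
19 | C1,C2 cyclic methyl orthoacetate (mixture at the orthoester carbon) | COC1(C)O[C@H]2[C@@H](O1)[C@H](O)C=C(COC(=O)c3ccccc3)[C@@H]2OC(=O)c3ccccc3 | intermediate
20 | CNP0213675.1 | CC(=O)O[C@H]1[C@@H](O)[C@H](O)C=C(COC(=O)c2ccccc2)[C@@H]1OC(=O)c1ccccc1 | target

Total step count: 11. Longest linear sequence: 11 steps (1 to 20).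

Steps most likely to fail

Step 9. Facial selection at the aldehyde may be weak or reversed, for instance if chromium also binds O1 and draws the carbonyl oxygen into the pseudoaxial site. The fallback sets out from 14. The ring closure is run as planned and the C3-epimeric cyclohexenol F1 is carried on. A Mitsunobu reaction with chloroacetic acid (PPh3, DIAD, toluene, 0 °C) inverts the allylic carbinol to the C3 chloroacetate F2. Thiourea (NaHCO3, EtOH/THF, 50 °C) then removes the chloroacetyl group in the presence of both benzoates, and the material comes back to the route at 17.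

Step 4. Exchange of the C6 alkoxide at the alkoxysilane centre of the Grignard reagent could tether the nucleophile and open a syn delivery channel, which would erode the alkene geometry. The fallback sets out from 6 and uses a silicon-free C7 donor.
- Vinylmagnesium chloride with catalytic CuI (THF, 0 °C to rt), then I2, should give the 2-vinyl iodoalkenol F3 by the same chelate-controlled anti addition.
- OsO4 (cat.)/NMO should attack only the electron-richer terminal vinyl group, giving the triol F4.
- NaIO4 cleaves the new glycol to the β-iodo enal F5.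
- Luche reduction (NaBH4, CeCl3·7H2O, MeOH, −40 °C) brings the material back at 11.

Step 11. The hemiorthoester may collapse towards the C2 ester, or the acetyl group may later migrate from O1 to the cis O2. The fallback sets out from 18 and masks the other two hydroxyls instead of relying on the ring-opening rule.
- Butane-2,3-dione, HC(OMe)3 and CSA in MeOH at rt should lock the trans-diequatorial O2/O3 pair as the butane-2,3-diacetal F6 and leave only C1–OH free.
- Ac2O/pyridine/DMAP gives the C1 acetate F7.
- Cold TFA/H2O (9:1) in CH2Cl2 removes the diacetal and reaches 20.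

Further compounds
F1 | step 9 | C3 epimer of 17 (C3–OH cis to O2) | CC1(C)O[C@H]2[C@@H](O1)[C@@H](O)C=C(COC(=O)c3ccccc3)[C@@H]2OC(=O)c3ccccc3
F2 | step 9 | C3 chloroacetate of 17 (C3 oxygen trans to O2) | CC1(C)O[C@H]2[C@@H](O1)[C@H](OC(=O)CCl)C=C(COC(=O)c3ccccc3)[C@@H]2OC(=O)c3ccccc3
F3 | step 4 | 2-vinyl iodoalkenol (vinyl on C5; iodine cis to C6; C6–OH free; C3–OTBS) | CC1(C)O[C@H]([C@@H](O)/C(C=C)=C\I)[C@@H](O1)CO[Si](C)(C)C(C)(C)C
F4 | step 4 | triol from dihydroxylation of the vinyl group (mixture at the new carbinol) | CC1(C)O[C@H]([C@@H](O)/C(C(O)CO)=C\I)[C@@H](O1)CO[Si](C)(C)C(C)(C)C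
F5 | step 4 | β-iodo enal (C7 as aldehyde; iodine cis to C6) | CC1(C)O[C@H]([C@@H](O)/C(C=O)=C\I)[C@@H](O1)CO[Si](C)(C)C(C)(C)C
F6 | step 11 | O2,O3-butane-2,3-diacetal of 18 (both acetal methoxy groups axial; C1–OH free) | O[C@H]1[C@H]2O[C@](C)(OC)[C@@](C)(OC)O[C@@H]2C=C(COC(=O)c3ccccc3)[C@@H]1OC(=O)c3ccccc3
F7 | step 11 | C1 acetate of F6 | CC(=O)O[C@H]1[C@H]2O[C@](C)(OC)[C@@](C)(OC)O[C@@H]2C=C(COC(=O)c3ccccc3)[C@@H]1OC(=O)c3ccccc3
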